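Everything rests on cutting the bond between C7, the inner carbon of the exocyclic C7=C14H2 alkene on ring carbon C1, and the carbinol carbon C8. This 2-substituted allylic alcohol unit is the retron of a Nozaki–Hiyama–Kishi alkenylation. In one operation a ligand-controlled Ni/Cr coupling joins the two halves, forms C7–C8 and sets C8, while ketone, ester, hydroxyl and oxirane groups stay untouched. Its precursors are a cyclohexenone 2-iodoalkene with C1, C2 and C6 already set, whose enone is the latent C3 carbinol and C4–C5 oxirane, and the enantiopure β,γ-epoxy aldehyde C8–C13. Luche reduction and hydroxyl-directed epoxidation then finish the ring.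

Key step: step 9

Numbering used below: ring C1 (bears the side chain), C2 (CHOAng next to the carbinol), C3 (CHOH), C4 (C–CH3), C5 (oxirane CH), C6 (CHOAng); chain C7(=C14H2), C8 (CHOAng), C9, C10, C11 (with C12, C13). Ang = (Z)-2-methylbut-2-enoyl.
Remark: enone 1 is taken as a catalogue compound in enantiopure form.

Step 1
Reactants: 1 (4S)-4-(tert-butyldimethylsilyloxy)cyclohex-2-en-1-one
Product: 2 (4S)-4-(tert-butyldimethylsilyloxy)-6-methylcyclohex-2-en-1-one (both C6 epimers)
Conditions: LDA, THF, −78 °C; MeI, −78 → −20 °C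
Reagents that add atoms: iodomethane, CI
Why: Kinetic deprotonation at the α′-CH2 gives the cross-conjugated lithium enolate, and its C-alkylation (enolate alkylation) brings in the future C4 methyl group, the new centre being an inconsequential epimer mixture that becomes sp2 in step 3.

Step 2
Reactants: 2 (4S)-4-(tert-butyldimethylsilyloxy)-6-methylcyclohex-2-en-1-one; 3 (1-bromovinyl)trimethylsilane
Product: 5 (4S,5S)-4-(tert-butyldimethylsilyloxy)-2-methyl-5-[1-(trimethylsilyl)vinyl]cyclohexan-1-one (both C2 epimers), via 1-(trimethylsilyl)vinylmagnesium bromide 4 (not isolated)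
Conditions: 3, Mg, THF; then CuBr·SMe2 (20 mol %), 2, THF, −78 → −40 °C; aq NH4Cl
Reagents that add atoms: magnesium, [Mg] (stays only in 4)
Why: Copper-catalysed conjugate addition of the α-silylvinyl Grignard reagent should occur anti to the neighbouring silyloxy group, as is usual for 4-silyloxycyclohexenones, which sets C1 trans to the C6 oxygen and brings in C7 and C14 as a masked 2-iodoalkene.

Step 3
Reactants: 5 (4S,5S)-4-(tert-butyldimethylsilyloxy)-2-methyl-5-[1-(trimethylsilyl)vinyl]cyclohexan-1-one
Product: 7 (4S,5S)-4-(tert-butyldimethylsilyloxy)-2-methyl-5-[1-(trimethylsilyl)vinyl]cyclohex-2-en-1-one, via tetrasubstituted trimethylsilyl enol ether 6 (not isolated)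
Conditions: TMSCl, NaI, Et3N, MeCN, rt; then Pd(OAc)2 (10 mol %), O2 (1 atm), DMSO, rt
Reagents that add atoms: chlorotrimethylsilane, C[Si](C)(C)Cl (silyl group stays only in 6)
Why: Silylation under equilibrating conditions favours the tetrasubstituted enol ether on the methyl-bearing side, away from the hindered C1 flank, and Saegusa–Ito oxidation (aerobic variant) then gives the 2-methylcyclohexenone by β-hydride loss from the ring CH2, which removes the epimeric centre.

Step 4
Reactants: 7 (4S,5S)-4-(tert-butyldimethylsilyloxy)-2-methyl-5-[1-(trimethylsilyl)vinyl]cyclohex-2-en-1-one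
Product: 8 (4S,5S,6S)-4-(tert-butyldimethylsilyloxy)-6-hydroxy-2-methyl-5-[1-(trimethylsilyl)vinyl]cyclohex-2-en-1-one
Conditions: KHMDS, THF, −78 °C; 2-(phenylsulfonyl)-3-phenyloxaziridine, −78 °C; AcOH quench
Reagents that add atoms: 2-(phenylsulfonyl)-3-phenyloxaziridine, O=S(=O)(c1ccccc1)N1OC1c1ccccc1
Why: Kinetic α′-enolisation as with carvone followed by enolate hydroxylation with the N-sulfonyloxaziridine should deliver oxygen anti to the bulky C1 substituent, which gives the C2 alcohol trans to the side chain, that is the epimer needed for an inverting esterification.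

Step 5
Reactants: 8 (4S,5S,6S)-4-(tert-butyldimethylsilyloxy)-6-hydroxy-2-methyl-5-[1-(trimethylsilyl)vinyl]cyclohex-2-en-1-one; 9 angelic acid, (Z)-2-methylbut-2-enoic acid
Product: 10 (1R,5S,6S)-5-(tert-butyldimethylsilyloxy)-3-methyl-2-oxo-6-[1-(trimethylsilyl)vinyl]cyclohex-3-en-1-yl (Z)-2-methylbut-2-enoate
Conditions: PPh3, DIAD, toluene, 0 °C → rt
Reagents that add atoms: none
Why: Mitsunobu esterification activates the alcohol and not the acid, so that the angelate attacks C2 in an SN2 step that the adjacent carbonyl group accelerates, which inverts C2 to the cis relation with C1 found in the target and keeps the Z geometry of the acid.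

Step 6
Reactants: 10 (1R,5S,6S)-5-(tert-butyldimethylsilyloxy)-3-methyl-2-oxo-6-[1-(trimethylsilyl)vinyl]cyclohex-3-en-1-yl (Z)-2-methylbut-2-enoate
Product: 12 (1R,5S,6R)-5-hydroxy-6-(1-iodovinyl)-3-methyl-2-oxocyclohex-3-en-1-yl (Z)-2-methylbut-2-enoate, via silyl ether iodoalkene 11 (not isolated)
Conditions: NIS, MeCN, 0 °C, dark; then HF·pyridine, 0 °C → rt
Reagents that add atoms: N-iodosuccinimide, O=C1CCC(=O)N1I
Why: Electrophilic ipso-iododesilylation replaces the vinylic silyl group by iodine without touching the electron-poor enone and angelate alkenes, and cleavage of the silyl ether with buffered HF in the same flask frees the C6 hydroxyl group with no change at any stereocentre.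

Step 7
Reactants: 13 4-methylpent-3-en-1-ol
Product: 14 2-[(2R)-3,3-dimethyloxiran-2-yl]ethan-1-ol
Conditions: D-fructose-derived ketone (30 mol %), Oxone, K2CO3, Bu4NHSO4 (cat.), MeCN–CH2(OMe)2 / aq Na2B4O7–EDTA buffer, 0 °C
Reagents that add atoms: potassium peroxymonosulfate (Oxone), [K+].[O-]S(=O)(=O)OO
Why: Shi epoxidation through the spiro transition state of the dioxirane from the D-fructose-derived ketone should give the R oxirane (C10) from this trisubstituted alkene, and the basic buffer prevents cyclisation of the epoxy alcohol.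

Step 8
Reactants: 14 2-[(2R)-3,3-dimethyloxiran-2-yl]ethan-1-ol
Product: 15 [(2R)-3,3-dimethyloxiran-2-yl]acetaldehyde
Conditions: Dess–Martin periodinane, NaHCO3, CH2Cl2, 0 °C; used at once
Reagents that add atoms: none
Why: Buffered Dess–Martin oxidation stops at the aldehyde under almost neutral conditions, which avoids β-elimination of the β,γ-epoxy aldehyde and leaves C10 untouched.

Step 9
Reactants: 12 (1R,5S,6R)-5-hydroxy-6-(1-iodovinyl)-3-methyl-2-oxocyclohex-3-en-1-yl (Z)-2-methylbut-2-enoate; 15 [(2R)-3,3-dimethyloxiran-2-yl]acetaldehyde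
Product: 16 (1R,5S,6R)-6-{(3S)-4-[(2R)-3,3-dimethyloxiran-2-yl]-3-hydroxybut-1-en-2-yl}-5-hydroxy-3-methyl-2-oxocyclohex-3-en-1-yl (Z)-2-methylbut-2-enoate
Conditions: CrCl2 (15 mol %), chiral oxazoline–sulfonamide ligand (17 mol %), proton sponge (cat.), NiCl2·neocuproine (2 mol %), Mn (2 equiv), Cp2ZrCl2 (2.2 equiv), LiCl, MeCN, rt
Reagents that add atoms: none
Why: Ni(0) inserts into the C7–I bond of 12, the alkenyl group passes to Cr(III), and the alkenylchromium(III) species bound to the chiral oxazoline–sulfonamide ligand adds to the aldehyde carbon C8 of 15, while Mn(0) returns Cr(III) to Cr(II) and Cp2ZrCl2 frees the chromium alkoxide so that chromium stays catalytic. The closest known reaction type is the catalytic asymmetric Nozaki–Hiyama–Kishi coupling of 2-iodo-1-alkenes with aliphatic aldehydes. No ring is closed. The only new stereocentre, C8, is set by the ligand on chromium (reagent control, with the ligand enantiomer that gives the 8S carbinol), so neither the remote C10 nor the crowded C1 environment has to direct the addition. The step needs attack on the aldehyde alone in the presence of the enone, an ester, a free hydroxyl group and an oxirane, and no enolisation of the β,γ-epoxy aldehyde; the low basicity and strong aldehyde preference of alkenylchromium reagents secure this, the trisubstituted enone is hindered, and the low stationary Cr(II) level should spare the α′-acyloxy ketone. No alkene geometry issue arises because C7=C14H2 is 1,1-disubstituted.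

Step 10
Reactants: 16 enone diol from step 9; 9 angelic acid
Product: 18 tris-angelate enone (3-oxo-Δ4 compound with O2, O6 and O8 angeloylated and C1, C2, C6, C8, C10 as in 20), via angelic 2,4,6-trichlorobenzoic anhydride 17 (not isolated)
Conditions: 9 (5 equiv), 2,4,6-Cl3C6H2COCl, Et3N, toluene, rt; then 16, 80 °C
Reagents that add atoms: 2,4,6-trichlorobenzoyl chloride, O=C(Cl)c1c(Cl)cc(Cl)cc1Cl (aroyl group stays only in 17)
Why: Yamaguchi-type esterification through the mixed aroyl anhydride without nucleophilic catalyst is the standard way to acylate hindered secondary alcohols with angelic acid without Z to E isomerisation, and it esterifies O6 and O8 in one operation with retention at both carbons.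

Step 11
Reactants: 18 tris-angelate enone
Product: 19 tris-angelate allylic alcohol (3S carbinol, hydroxyl cis to O2 and to the C1 chain, C4=C5 alkene)
Conditions: NaBH4, CeCl3·7H2O, MeOH, −78 °C
Reagents that add atoms: none
Why: Luche reduction gives clean 1,2-reduction of the enone in the presence of the three unsaturated esters, and hydride attack anti to the pseudo-axial C2 ester oxygen (polar Felkin–Anh, as in carvone to cis-carveol) should place the C3 hydroxyl group cis to O2 and to the C1 chain.

Step 12
Reactants: 19 tris-angelate allylic alcohol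
Product: 20 target CNP0147918.1
Conditions: VO(acac)2 (5 mol %), t-BuOOH (decane), CH2Cl2, 0 °C
Reagents that add atoms: tert-butyl hydroperoxide, CC(C)(C)OO
Why: Vanadium-catalysed hydroxyl-directed epoxidation delivers oxygen to the C4=C5 alkene from the face of the C3 hydroxyl group, which is also the face anti to the C6 ester, so that C4 and C5 are set together, while the 1,1-disubstituted C7=C14 alkene and the electron-poor angelates are not allylic-alcohol alkenes and stay intact.

Compound list
1 | (4S)-4-(tert-butyldimethylsilyloxy)cyclohex-2-en-1-one | O=C1C=C[C@@H](O[Si](C)(C)C(C)(C)C)CC1 | starting material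
2 | (4S)-4-(tert-butyldimethylsilyloxy)-6-methylcyclohex-2-en-1-one (C6 epimers) | O=C1C=C[C@@H](O[Si](C)(C)C(C)(C)C)CC1C | intermediate
3 | (1-bromovinyl)trimethylsilane | C=C(Br)[Si](C)(C)C | starting material
4 | 1-(trimethylsilyl)vinylmagnesium bromide | C=C([Mg]Br)[Si](C)(C)C | intermediate
5 | (4S,5S)-4-(tert-butyldimethylsilyloxy)-2-methyl-5-[1-(trimethylsilyl)vinyl]cyclohexan-1-one (C2 epimers, 4,5-trans) | C=C([Si](C)(C)C)[C@H]1CC(=O)C(C)C[C@@H]1O[Si](C)(C)C(C)(C)C | intermediate
6 | tetrasubstituted trimethylsilyl enol ether of 5 | C=C([Si](C)(C)C)[C@H]1CC(O[Si](C)(C)C)=C(C)C[C@@H]1O[Si](C)(C)C(C)(C)C | intermediate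
7 | (4S,5S)-4-(tert-butyldimethylsilyloxy)-2-methyl-5-[1-(trimethylsilyl)vinyl]cyclohex-2-en-1-one | C=C([Si](C)(C)C)[C@H]1CC(=O)C(C)=C[C@@H]1O[Si](C)(C)C(C)(C)C | intermediate
8 | (4S,5S,6S)-4-(tert-butyldimethylsilyloxy)-6-hydroxy-2-methyl-5-[1-(trimethylsilyl)vinyl]cyclohex-2-en-1-one | C=C([Si](C)(C)C)[C@H]1[C@H](O)C(=O)C(C)=C[C@@H]1O[Si](C)(C)C(C)(C)C | intermediate
9 | angelic acid, (Z)-2-methylbut-2-enoic acid | C/C=C(/C)C(=O)O | starting material
10 | (1R,5S,6S)-5-(tert-butyldimethylsilyloxy)-3-methyl-2-oxo-6-[1-(trimethylsilyl)vinyl]cyclohex-3-en-1-yl angelate | C=C([Si](C)(C)C)[C@H]1[C@@H](OC(=O)/C(C)=C\C)C(=O)C(C)=C[C@@H]1O[Si](C)(C)C(C)(C)C | intermediate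
11 | (1R,5S,6S)-5-(tert-butyldimethylsilyloxy)-6-(1-iodovinyl)-3-methyl-2-oxocyclohex-3-en-1-yl angelate | C=C(I)[C@H]1[C@@H](OC(=O)/C(C)=C\C)C(=O)C(C)=C[C@@H]1O[Si](C)(C)C(C)(C)C | intermediate
12 | (1R,5S,6R)-5-hydroxy-6-(1-iodovinyl)-3-methyl-2-oxocyclohex-3-en-1-yl angelate | C=C(I)[C@H]1[C@@H](OC(=O)/C(C)=C\C)C(=O)C(C)=C[C@@H]1O | intermediate
13 | 4-methylpent-3-en-1-ol | CC(C)=CCCO | starting material
14 | 2-[(2R)-3,3-dimethyloxiran-2-yl]ethan-1-ol | OCC[C@H]1OC1(C)C | intermediate
15 | [(2R)-3,3-dimethyloxiran-2-yl]acetaldehyde | O=CC[C@H]1OC1(C)C | intermediate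
16 | (1R,5S,6R)-6-{(3S)-4-[(2R)-3,3-dimethyloxiran-2-yl]-3-hydroxybut-1-en-2-yl}-5-hydroxy-3-methyl-2-oxocyclohex-3-en-1-yl angelate | C=C([C@H]1[C@@H](OC(=O)/C(C)=C\C)C(=O)C(C)=C[C@@H]1O)[C@H](C[C@H]1OC1(C)C)O | intermediate
17 | angelic 2,4,6-trichlorobenzoic anhydride | C/C=C(/C)C(=O)OC(=O)c1c(Cl)cc(Cl)cc1Cl | intermediate
18 | tris-angelate enone (3-oxo, C4=C5) | C=C([C@H]1[C@@H](OC(=O)/C(C)=C\C)C(=O)C(C)=C[C@@H]1OC(=O)/C(C)=C\C)[C@H](C[C@H]1OC1(C)C)OC(=O)/C(C)=C\C | intermediate
19 | tris-angelate allylic alcohol (3S-OH, C4=C5) | C=C([C@H]1[C@@H](OC(=O)/C(C)=C\C)[C@@H](O)C(C)=C[C@@H]1OC(=O)/C(C)=C\C)[C@H](C[C@H]1OC1(C)C)OC(=O)/C(C)=C\C | intermediate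
20 | CNP0147918.1 | C=C([C@H]1[C@@H](OC(=O)/C(C)=C\C)[C@@H](O)[C@@]2(C)O[C@H]2[C@@H]1OC(=O)/C(C)=C\C)[C@H](C[C@H]1OC1(C)C)OC(=O)/C(C)=C\C | target

Total steps: 12. Longest linear sequence: 10 steps (steps 1–6 and 9–12, from 1).

Steps most likely to fail

Step 9. The β,γ-epoxy aldehyde may be consumed by Lewis-acid opening or β-elimination before it is attacked. Electron transfer from the low-valent metals to the α′-acyloxy enone may compete. Facial selectivity at C8 may erode on this crowded alkenyl partner. The fallback puts the side-chain oxirane in after the coupling. It sets out from 13, which is oxidised with buffered Dess–Martin periodinane to 4-methylpent-3-enal F3. The same Ni/Cr coupling with 12 gives the prenyl-type enone diol F4. Double angeloylation as in step 10 gives the triester diene F5. A Shi epoxidation, selective for the only electron-rich trisubstituted alkene (C10=C11), comes back to the route at 18.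

Step 5. The activated C2 oxygen may be lost by elimination toward C1 followed by aromatisation. Substitution next to the bulky C1 group may be slow, and the pseudo-axial ester may epimerise. The fallback replaces alcohol activation by halide displacement and sets out from 7. TMSOTf and Et3N give the cross-conjugated silyl dienol ether F1. NBS brominates it anti to the C1 group to give the trans α′-bromo ketone F2. Caesium angelate (from 9 and Cs2CO3, DMF, rt) then displaces bromide with inversion, and the sequence comes back to the route at 10.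

Step 10. The activated angelate may isomerise from Z to E. Acylation of the hindered C8 hydroxyl group may stay incomplete, and C2 may epimerise during prolonged heating with amine. The fallback builds the acyl groups on the alcohol oxygens by palladium-catalysed alkoxycarbonylation. Diol 16, (Z)-2-bromobut-2-ene, CO, a Pd(0)–bisphosphine catalyst and i-Pr2NEt in toluene at 60 °C should form Z-configured acylpalladium species, which the two hydroxyl groups capture. It sets out from 16 and comes back at 18 without a new isolable compound.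

Further compounds
F1 | step 5 | cross-conjugated trimethylsilyl dienol ether of 7 | C=C([Si](C)(C)C)[C@H]1C=C(O[Si](C)(C)C)C(C)=C[C@@H]1O[Si](C)(C)C(C)(C)C
F2 | step 5 | trans α′-bromo ketone, (4S,5S)-6-bromo-4-(tert-butyldimethylsilyloxy)-2-methyl-5-[1-(trimethylsilyl)vinyl]cyclohex-2-en-1-one with bromine anti to the C5 group | C=C([Si](C)(C)C)[C@H]1[C@H](Br)C(=O)C(C)=C[C@@H]1O[Si](C)(C)C(C)(C)C
F3 | step 9 | 4-methylpent-3-enal | CC(C)=CCC=O
F4 | step 9 | prenyl-type enone diol (8S, C10=C11 alkene) | C=C([C@H]1[C@@H](OC(=O)/C(C)=C\C)C(=O)C(C)=C[C@@H]1O)[C@H](CC=C(C)C)O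
F5 | step 9 | triester diene (tris-angelate enone with C10=C11 alkene) | C=C([C@H]1[C@@H](OC(=O)/C(C)=C\C)C(=O)C(C)=C[C@@H]1OC(=O)/C(C)=C\C)[C@H](CC=C(C)C)OC(=O)/C(C)=C\C
F0 | step 10 | none | none
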